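Everything rests on cutting the diaryl ether bond between C5 of ring A (C1 carries the carbinol) and the phenolic oxygen of ring B. In the target that aryloxy oxygen stands ortho to the free C4–OH of ring A. C3 on the other flank also bears oxygen, so the C3/C4/C5 array maps onto a symmetric 3,5-dibromo-4-hydroxyphenyl ring. Oxidising this ring, trapping it with the ring-B 2,6-dichlorophenol oxygen and reducing with zinc closes the 18-membered macrocycle in one operation. One bromine survives as the handle for the C3 oxygen. The precursor is the open B–C–D–A chain with both halophenols free, the (S)-carbinol silylated and the ring-C oxygen benzylated.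

Key step: step 12

Remark on configuration: with O > ring A > CH2 > H, the carbinol carbon of the target is (S).
Remark on salts: phenoxides and alkoxides that exist only while base is present are treated as their parent compounds.
Remarks on design:
- Both ring-A bromines arrive with the ring-A building block. No electrophilic bromination is therefore run beside the electron-rich rings C and D or the carbinol.
- The ring-C oxygen is benzylated from the start, because a methyl ether would need a Lewis-acid cleavage that the oxygenated benzylic carbinol would not tolerate.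
- The last catechol oxygen is installed by borylation–oxidation on the O-benzylated phenol. This avoids hot hydroxide acting on a para-hydroxybenzylic silyl ether.
- The oxidation is buffered with pyridine to protect the silyl ether from the nitric acid it releases.

Step 1
Reactants: 1 2-fluoro-3-hydroxybenzaldehyde
Product: 2 3-(benzyloxy)-2-fluorobenzaldehyde
Conditions: BnBr, K2CO3, DMF, rt
Reagents that add atoms: benzyl bromide, BrCc1ccccc1
Why: Williamson ether synthesis on the acidic ortho-fluorophenol installs the hydrogenolysable ring-C protecting group before any sensitive function exists.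

Step 2
Reactants: 2 3-(benzyloxy)-2-fluorobenzaldehyde; 3 methyl 2-(3-hydroxyphenyl)acetate
Product: 4 methyl 2-{3-[2-(benzyloxy)-6-formylphenoxy]phenyl}acetate
Conditions: K2CO3, DMF, 110 °C
Reagents that add atoms: none
Why: Nucleophilic aromatic substitution through a Meisenheimer adduct should work because the fluorine is ortho to the formyl group, and carbonate is too weak a base to enolise the arylacetate appreciably.

Step 3
Reactants: 4 methyl 2-{3-[2-(benzyloxy)-6-formylphenoxy]phenyl}acetate
Product: 5 methyl 2-{3-[2-(benzyloxy)-6-ethenylphenoxy]phenyl}acetate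
Conditions: MePPh3Br, NaHMDS, THF, 0 °C; then 4, −78 → 0 °C
Reagents that add atoms: methyltriphenylphosphonium bromide, C[P+](c1ccccc1)(c1ccccc1)c1ccccc1.[Br-]
Why: Wittig methylenation is much faster at the aldehyde than at the ester, so the styrene should form chemoselectively at low temperature.

Step 4
Reactants: 5 methyl 2-{3-[2-(benzyloxy)-6-ethenylphenoxy]phenyl}acetate; 6 4-bromo-2,6-dichlorophenol
Product: 8 methyl 2-{3-[2-(benzyloxy)-6-[2-(3,5-dichloro-4-hydroxyphenyl)ethyl]phenoxy]phenyl}acetate, via 9-BBN alkylborane 7 (not isolated)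
Conditions: 9-BBN-H, THF, 0 °C → rt; then 6, PdCl2(dppf) (cat.), K2CO3, DMF–H2O, 55 °C
Reagents that add atoms: 9-borabicyclo[3.3.1]nonane (boron unit of 7 only), B1C2CCCC1CCC2
Why: Anti-Markovnikov hydroboration of the styrene followed by B-alkyl Suzuki–Miyaura coupling builds the ring B–CH2CH2–ring C bridge directly at the saturated level, with Pd(0) inserting into C–Br rather than the two C–Cl bonds and the phenol carried as its potassium salt.

Step 5
Reactants: 8 methyl 2-{3-[2-(benzyloxy)-6-[2-(3,5-dichloro-4-hydroxyphenyl)ethyl]phenoxy]phenyl}acetate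
Product: 9 2-{3-[2-(benzyloxy)-6-[2-(3,5-dichloro-4-hydroxyphenyl)ethyl]phenoxy]phenyl}-N-methoxy-N-methylacetamide
Conditions: MeNH(OMe)·HCl, iPrMgCl, THF, −20 → 0 °C
Reagents that add atoms: N,O-dimethylhydroxylamine hydrochloride, CNOC.Cl
Why: Aminolysis of the ester by the chloromagnesium amide of N,O-dimethylhydroxylamine should give the Weinreb amide, with one extra equivalent of base spent on the phenol.

Step 6
Reactants: 10 2,6-dibromophenol
Product: 11 2,6-dibromo-4-iodophenol
Conditions: NIS, TsOH (cat.), MeCN, rt
Reagents that add atoms: N-iodosuccinimide, O=C1CCC(=O)N1I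
Why: Electrophilic aromatic iodination can only go para to the hydroxyl group because both ortho positions carry bromine.

Step 7
Reactants: 11 2,6-dibromo-4-iodophenol
Product: 12 (2,6-dibromo-4-iodophenoxy)triisopropylsilane
Conditions: TIPSOTf, 2,6-lutidine, CH2Cl2, 0 °C → rt
Reagents that add atoms: triisopropylsilyl triflate, CC(C)[Si](C(C)C)(C(C)C)OS(=O)(=O)C(F)(F)F
Why: Silyl ether formation with the reactive triflate overcomes the flanking bromines, and the bulky TIPS group should then withstand organomagnesium reagents and the formic acid medium.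

Step 8
Reactants: 12 (2,6-dibromo-4-iodophenoxy)triisopropylsilane; 9 2-{3-[2-(benzyloxy)-6-[2-(3,5-dichloro-4-hydroxyphenyl)ethyl]phenoxy]phenyl}-N-methoxy-N-methylacetamide
Product: 14 2-{3-[2-(benzyloxy)-6-[2-(3,5-dichloro-4-hydroxyphenyl)ethyl]phenoxy]phenyl}-1-[3,5-dibromo-4-(triisopropylsilyloxy)phenyl]ethan-1-one, via arylmagnesium chloride 13 (not isolated)
Conditions: 12, iPrMgCl·LiCl, THF, −40 °C; then 9 (phenol pre-deprotonated with 1 equiv iPrMgCl), −40 → 0 °C; aq NH4Cl
Reagents that add atoms: isopropylmagnesium chloride (MgCl of 13 only), CC(C)[Mg]Cl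
Why: Iodine–magnesium exchange is far faster than bromine–magnesium exchange at −40 °C, and the Weinreb ketone synthesis stops at the chelated tetrahedral adduct, so a single acylation should give the aryl benzyl ketone with both bromines already in place.

Step 9
Reactants: 14 2-{3-[2-(benzyloxy)-6-[2-(3,5-dichloro-4-hydroxyphenyl)ethyl]phenoxy]phenyl}-1-[3,5-dibromo-4-(triisopropylsilyloxy)phenyl]ethan-1-one
Product: 15 (1S)-2-{3-[2-(benzyloxy)-6-[2-(3,5-dichloro-4-hydroxyphenyl)ethyl]phenoxy]phenyl}-1-[3,5-dibromo-4-(triisopropylsilyloxy)phenyl]ethan-1-ol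
Conditions: RuCl(p-cymene)[(S,S)-TsDPEN] (cat.), HCO2H–Et3N 5:2, CH2Cl2, 30 °C
Reagents that add atoms: none
Why: In the Noyori–Ikariya asymmetric transfer hydrogenation the (S,S)-catalyst holds the carbonyl-conjugated ring A against its η6-arene (CH/π contact) and delivers hydride to the Re face, which should set the (S)-carbinol as it does for acetophenone-type aryl alkyl ketones.

Step 10
Reactants: 15 (1S)-alcohol with ring-A O-TIPS and free ring-B phenol
Product: 16 (S)-tris-silyl ether (carbinol O-TBS; ring-B O-TBS; ring-A O-TIPS)
Conditions: TBSCl, imidazole, DMF, rt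
Reagents that add atoms: tert-butyldimethylsilyl chloride, CC(C)(C)[Si](C)(C)Cl
Why: Imidazole-promoted silylation caps the carbinol without touching its C–O bond and unavoidably also caps the ring-B phenol, which the next step releases.

Step 11
Reactants: 16 (S)-tris-silyl ether
Product: 17 open-chain (S)-precursor 4-[(1S)-1-(tert-butyldimethylsilyloxy)-2-{3-[2-(benzyloxy)-6-[2-(3,5-dichloro-4-hydroxyphenyl)ethyl]phenoxy]phenyl}ethyl]-2,6-dibromophenol
Conditions: TBAF, AcOH, THF, 0 °C
Reagents that add atoms: none
Why: Buffered fluoride desilylation discriminates by leaving-group ability, since the two halophenoxides (pKa near 7) leave silicon quickly while the secondary alkyl TBS ether reacts much more slowly, and acetic acid keeps the para-hydroxybenzylic silyl ether away from free phenoxide.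

Step 12
Reactants: 17 open-chain (S)-precursor with 2,6-dibromophenol (ring A) and 2,6-dichlorophenol (ring B) termini
Product: 19 (S)-macrocyclic bromophenol (ring A 3-bromo-4-hydroxy-5-aryloxy; ring B dichloro; ring C O-benzyl; carbinol O-TBS), via quinol methyl ether dienone 18 (not isolated)
Conditions: Tl(NO3)3·3H2O, pyridine, THF–MeOH, ca. 1 mM, 0 °C → rt; then Zn, AcOH, 0 °C → rt
Reagents that add atoms: methanol (methoxy group of 18 only, lost again on reduction), CO
Why: Thallium(III) binds the more easily oxidised ring-A phenol and takes two electrons to give a phenoxenium-type cation; the ring-B phenol oxygen adds to a bromine-bearing ortho carbon, bromide departs, methanol caps the para carbon C1 to give dienone 18, and zinc returns 18 to the phenol with loss of methanol, so the net change is C–Br to C–OAr. The closest known reaction type is the thallium(III) nitrate (or anodic) oxidative cyclisation of open-chain bis(o,o'-dihalophenols) to macrocyclic diaryl ethers followed by zinc reduction. The single 18-membered ring closes by intramolecular O-attack on an sp2 carbon of the dearomatised ring under high dilution, which spares the route a metal-catalysed C–O coupling at a phenol flanked by two halogens. No lasting stereocentre is made, because the quaternary carbon of 18 is erased on rearomatisation, and the (S)-carbinol is a spectator protected against ionisation by its poor silyloxy leaving group, the meta halogen and the pyridine buffer. The step needs ring A to be oxidised and ring B to act as nucleophile, which the lower oxidation potential of a dibromophenol relative to a dichlorophenol should secure, while both C–Br carbons lead to the same constitution and chlorine and alkyl groups block every ortho and para carbon of ring B so that only O–C coupling is open. Ring C stays benzylated because a free, more electron-rich phenol there would be oxidised first, and the product is stored in the flask as the already oxidised 18, which limits over-oxidation.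

Step 13
Reactants: 19 (S)-macrocyclic bromophenol
Product: 20 (S)-macrocyclic ring-A C4 benzyl ether (ring A 3-bromo-4-benzyloxy-5-aryloxy)
Conditions: BnBr, K2CO3, DMF, rt
Reagents that add atoms: benzyl bromide, BrCc1ccccc1
Why: Williamson benzylation masks the C4 phenol para to the carbinol, which shuts off quinone methide formation under later basic conditions and costs no extra step because it falls in the hydrogenolysis.

Step 14
Reactants: 20 (S)-macrocyclic ring-A C4 benzyl ether
Product: 22 (S)-macrocyclic C3 phenol (ring A 3-hydroxy-4-benzyloxy-5-aryloxy), via aryl pinacol boronate 21 (not isolated)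
Conditions: B2pin2, PdCl2(dppf) (cat.), KOAc, 1,4-dioxane, 85 °C; then 30% H2O2, THF–pH 7 buffer, 0 °C → rt
Reagents that add atoms: bis(pinacolato)diboron (Bpin of 21 only), CC1(C)OB(OC1(C)C)B1OC(C)(C)C(C)(C)O1; hydrogen peroxide, OO
Why: Miyaura borylation with a dppf catalyst engages the C–Br bond and not the flanked C–Cl bonds, and the oxidative 1,2-aryl shift from boron to oxygen then installs the C3 hydroxyl group under near-neutral conditions.

Step 15
Reactants: 22 (S)-macrocyclic C3 phenol
Product: 23 (S)-O-TBS ether of the target (all four phenols free; no halogen)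
Conditions: H2 (1–3 bar), 10% Pd/C, NaOAc, MeOH–EtOAc, rt
Reagents that add atoms: none
Why: Heterogeneous catalytic hydrogenolysis cleaves both aryl benzyl ethers and, with acetate as HCl scavenger, both C–Cl bonds, while the bulky secondary silyl ether in a medium free of strong acid should shield the benzylic C–O bond and its configuration.

Step 16
Reactants: 23 (S)-O-TBS ether of the target
Product: 24 target CNP0333307.1, (S)-configured
Conditions: TBAF, AcOH, THF, 0 °C → rt, Ar
Reagents that add atoms: none
Why: Fluoride-induced desilylation buffered by acetic acid breaks only the Si–O bond, so the (S)-configured C–O bond is untouched and neither phenoxide-driven quinone methide formation nor acid ionisation should intervene.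

Compound list
1 | 2-fluoro-3-hydroxybenzaldehyde | O=Cc1cccc(O)c1F | starting material
2 | 3-(benzyloxy)-2-fluorobenzaldehyde | O=Cc1cccc(OCc2ccccc2)c1F | intermediate
3 | methyl 2-(3-hydroxyphenyl)acetate | COC(=O)Cc1cccc(O)c1 | starting material
4 | methyl 2-{3-[2-(benzyloxy)-6-formylphenoxy]phenyl}acetate | O=Cc1cccc(OCc2ccccc2)c1Oc1cccc(c1)CC(=O)OC | intermediate
5 | methyl 2-{3-[2-(benzyloxy)-6-ethenylphenoxy]phenyl}acetate | C=Cc1cccc(OCc2ccccc2)c1Oc1cccc(c1)CC(=O)OC | intermediate
6 | 4-bromo-2,6-dichlorophenol | Oc1c(Cl)cc(Br)cc1Cl | starting material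
7 | 9-BBN alkylborane from 5 (boron on the terminal carbon) | C1CC2CCCC(C1)B2CCc1cccc(OCc2ccccc2)c1Oc1cccc(c1)CC(=O)OC | intermediate
8 | B–C–D methyl ester with free ring-B phenol | Oc1c(Cl)cc(cc1Cl)CCc1cccc(OCc2ccccc2)c1Oc1cccc(c1)CC(=O)OC | intermediate
9 | B–C–D Weinreb amide | Oc1c(Cl)cc(cc1Cl)CCc1cccc(OCc2ccccc2)c1Oc1cccc(c1)CC(=O)N(C)OC | intermediate
10 | 2,6-dibromophenol | Oc1c(Br)cccc1Br | starting material
11 | 2,6-dibromo-4-iodophenol | Oc1c(Br)cc(I)cc1Br | intermediate
12 | (2,6-dibromo-4-iodophenoxy)triisopropylsilane | CC(C)[Si](C(C)C)(C(C)C)Oc1c(Br)cc(I)cc1Br | intermediate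
13 | 3,5-dibromo-4-(triisopropylsilyloxy)phenylmagnesium chloride | CC(C)[Si](C(C)C)(C(C)C)Oc1c(Br)cc([Mg]Cl)cc1Br | intermediate
14 | aryl benzyl ketone (ring-A O-TIPS, ring-B OH) | Oc1c(Cl)cc(cc1Cl)CCc1cccc(OCc2ccccc2)c1Oc1cccc(c1)CC(=O)c1cc(Br)c(O[Si](C(C)C)(C(C)C)C(C)C)c(Br)c1 | intermediate
15 | (S)-alcohol (ring-A O-TIPS, ring-B OH) | Oc1c(Cl)cc(cc1Cl)CCc1cccc(OCc2ccccc2)c1Oc1cccc(c1)C[C@H](O)c1cc(Br)c(O[Si](C(C)C)(C(C)C)C(C)C)c(Br)c1 | intermediate
16 | (S)-tris-silyl ether | CC(C)(C)[Si](C)(C)Oc1c(Cl)cc(cc1Cl)CCc1cccc(OCc2ccccc2)c1Oc1cccc(c1)C[C@H](O[Si](C)(C)C(C)(C)C)c1cc(Br)c(O[Si](C(C)C)(C(C)C)C(C)C)c(Br)c1 | intermediate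
17 | open-chain (S)-precursor, dibromophenol and dichlorophenol termini | Oc1c(Cl)cc(cc1Cl)CCc1cccc(OCc2ccccc2)c1Oc1cccc(c1)C[C@H](O[Si](C)(C)C(C)(C)C)c1cc(Br)c(O)c(Br)c1 | intermediate
18 | macrocyclic 2-aryloxy-6-bromo-4-methoxycyclohexa-2,5-dienone (either configuration at the methoxy carbon; carbinol S) | COC12C=C(Br)C(=O)C(=C1)Oc1c(Cl)cc(cc1Cl)CCc1cccc(OCc3ccccc3)c1Oc1cccc(c1)C[C@@H]2O[Si](C)(C)C(C)(C)C | intermediate
19 | (S)-macrocyclic bromophenol | Brc1cc2cc(c1O)Oc1c(Cl)cc(cc1Cl)CCc1cccc(OCc3ccccc3)c1Oc1cccc(c1)C[C@@H]2O[Si](C)(C)C(C)(C)C | intermediate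
20 | (S)-macrocyclic ring-A benzyl ether | Brc1cc2cc(c1OCc3ccccc3)Oc1c(Cl)cc(cc1Cl)CCc1cccc(OCc3ccccc3)c1Oc1cccc(c1)C[C@@H]2O[Si](C)(C)C(C)(C)C | intermediate
21 | (S)-macrocyclic aryl pinacol boronate | CC1(C)OB(OC1(C)C)c1cc2cc(c1OCc3ccccc3)Oc1c(Cl)cc(cc1Cl)CCc1cccc(OCc3ccccc3)c1Oc1cccc(c1)C[C@@H]2O[Si](C)(C)C(C)(C)C | intermediate
22 | (S)-macrocyclic C3 phenol | Oc1cc2cc(c1OCc3ccccc3)Oc1c(Cl)cc(cc1Cl)CCc1cccc(OCc3ccccc3)c1Oc1cccc(c1)C[C@@H]2O[Si](C)(C)C(C)(C)C | intermediate
23 | (S)-O-TBS ether of the target | Oc1cc2cc(c1O)Oc1ccc(cc1)CCc1cccc(O)c1Oc1cccc(c1)C[C@@H]2O[Si](C)(C)C(C)(C)C | intermediate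
24 | CNP0333307.1, (S) | Oc1cc2cc(c1O)Oc1ccc(cc1)CCc1cccc(O)c1Oc1cccc(c1)C[C@@H]2O | target

Total step count: 16.
Longest linear sequence: 14 steps (steps 1–5 and 8–16, from 1).

Steps most likely to fail

1. Step 12.
- The α-silyloxyalkyl group makes the para substituent of ring A a weaker donor, so the potential gap to ring B narrows and electron removal may shift to the wrong ring.
- The cationic stage may shed the benzylic hydrogen or the whole side chain.
- Chains may couple with each other instead of closing, and released acid may strip the silyl ether.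
- Fallback: close the same C5–O bond by a copper(II)-promoted Chan–Lam O-arylation, which needs no oxidised ring and is known to accept o,o'-dihalophenols and intramolecular cases. It sets out from 16 and returns at 19.
- A single bromine–magnesium exchange on ring A of 16 (iPrMgCl·LiCl, THF, −15 °C; the arylmagnesium formed resists a second exchange), then B(OMe)3 and mild aqueous hydrolysis, should give the fully silylated ring-A boronic acid F1.
- K2CO3 in MeOH at 0 °C should release only the ring-B phenol, because the aryl TBS ether solvolyses far faster than the flanked aryl TIPS ether or the alkyl TBS ether. This gives the phenol boronic acid F2.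
- Slow addition of F2 to Cu(OAc)2, pyridine and 4 Å sieves in CH2Cl2 under air should give the ring-A O-TIPS macrocycle F3.
- TBAF/AcOH at 0 °C removes the aryl TIPS group from F3 and gives 19.

2. Step 15.
- Cleavage of the C–Cl bonds buried beside the diaryl ether inside the macrocycle may stall. That invites forcing conditions and then hydrogenolysis of the benzylic C–O bond.
- Fallback: split the task, from 22 back to 23.
- A homogeneous palladium hydride cycle (Pd(OAc)2, bulky biaryl phosphine, HCO2Na, DMF, 80 °C) runs through oxidative addition into C–Cl, formate decarboxylation and reductive elimination. It cannot touch benzyl ethers or the benzylic silyl ether, and should give the chlorine-free dibenzyl ether F4.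
- A short hydrogenolysis under neutral conditions (H2, Pd/C, EtOAc–EtOH, rt), which releases no acid, then removes the two aryl benzyl ethers of F4 and gives 23.

3. Step 4.
- Oxidative addition into the electron-rich bromophenoxide may be slow. The alkylborane could then be lost by protodeboronation or β-hydride elimination, and the ester could be partly saponified.
- Fallback: form the bridge at the alkene level, from 5 and 6 back to 8.
- A Heck reaction of styrene 5 with 6 (Pd(OAc)2, P(o-tol)3, Et3N, DMF, 100 °C) should give the (E)-stilbene F5.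
- Diimide reduction of F5 (TsNHNH2, NaOAc, THF–H2O, reflux) saturates the C=C bond without touching C–Cl or O-benzyl bonds and gives 8.

Further compounds
F1 | step 12 | fully silylated (S)-ring-A boronic acid | CC(C)(C)[Si](C)(C)Oc1c(Cl)cc(cc1Cl)CCc1cccc(OCc2ccccc2)c1Oc1cccc(c1)C[C@H](O[Si](C)(C)C(C)(C)C)c1cc(Br)c(O[Si](C(C)C)(C(C)C)C(C)C)c(c1)B(O)O
F2 | step 12 | (S)-phenol boronic acid (ring-B OH free) | Oc1c(Cl)cc(cc1Cl)CCc1cccc(OCc2ccccc2)c1Oc1cccc(c1)C[C@H](O[Si](C)(C)C(C)(C)C)c1cc(Br)c(O[Si](C(C)C)(C(C)C)C(C)C)c(c1)B(O)O
F3 | step 12 | (S)-ring-A O-TIPS macrocycle | Brc1cc2cc(c1O[Si](C(C)C)(C(C)C)C(C)C)Oc1c(Cl)cc(cc1Cl)CCc1cccc(OCc3ccccc3)c1Oc1cccc(c1)C[C@@H]2O[Si](C)(C)C(C)(C)C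
F4 | step 15 | (S)-chlorine-free dibenzyl ether | Oc1cc2cc(c1OCc3ccccc3)Oc1ccc(cc1)CCc1cccc(OCc3ccccc3)c1Oc1cccc(c1)C[C@@H]2O[Si](C)(C)C(C)(C)C
F5 | step 4 | (E)-stilbene | Oc1c(Cl)cc(cc1Cl)/C=C/c1cccc(OCc2ccccc2)c1Oc1cccc(c1)CC(=O)OC
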